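**Retrosynthetic overview** (locants are the cyclodeca[b]furan numbering of the target: O1, C2 … C11a)
1. The ten-membered ring is closed last at C3a–C4: a decarboxylative α-acyloxy radical from a seco acid adds to the β-carbon of a 3-(silyloxymethyl)butenolide, and loss of silanolate in the same step gives the 3-methylidene lactone and sets C3a and C4.
2. Seco acid ⇐ cross-metathesis (C6=C7) of a butenolide carrying a terminal alkene with an itaconate-type acid that already bears the (R)-2-methylbutanoate (glyoxylic acid + methyl 2-(bromomethyl)acrylate, then O-acylation).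
3. Butenolide (first ring, C11a set) ⇐ Pd/CO lactonisation of a (Z)-γ-iodo allylic alcohol ⇐ CBS reduction ⇐ hydroiodination of an ynone ⇐ acetylide opening of a β-butenyl γ-butyrolactone.
4. β-Butenyl lactone (C10 set) ⇐ Cu-catalysed asymmetric conjugate addition of butenylmagnesium bromide to furan-2(5H)-one.
5. Ring order: lactone ring first (as butenolide), carbocycle second; the C10 hydroxymethyl group is carried unprotected throughout.

Assumption: Grignard solution 2, silyl ether 4 (silyl-protected propargyl alcohol) and (R)-2-methylbutanoic acid 13 are taken as commercial.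

**Route**

Step 1
Reactants: 1 furan-2(5H)-one; 2 but-3-en-1-ylmagnesium bromide
Product: 3 (4R)-4-(but-3-en-1-yl)oxolan-2-one
Conditions: CuBr·SMe2 (5 mol %), Tol-BINAP (6 mol %; enantiomer chosen for the 4R product), t-BuOMe, −78 °C; then 1 M HCl
Reagents that add atoms: none
Why: Copper-catalysed asymmetric conjugate addition of a Grignard reagent to an α,β-unsaturated lactone, in which the chiral bisphosphine–copper complex delivers the butenyl group to one enantioface and so sets the future C10 centre (R), while the lactone keeps the two oxygenated arms differentiated without protecting groups.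

Step 2
Reactants: 3 (4R)-4-(but-3-en-1-yl)oxolan-2-one; 4 tert-butyldimethyl(prop-2-yn-1-yloxy)silane
Product: 6 (6R)-1-[(tert-butyldimethylsilyl)oxy]-6-(hydroxymethyl)dec-9-en-2-yn-4-one, via lithium acetylide 5 (not isolated)
Conditions: 4, n-BuLi, THF, −78 °C; then 3, −78 °C; AcOH quench
Reagents that add atoms: none
Why: Acylation of a lithium acetylide by a lactone (ring-opening to the hydroxy ynone), where the tetrahedral lithium lactolate is stable at −78 °C so double addition is avoided and the existing stereocentre is untouched.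

Step 3
Reactants: 6 (6R)-1-[(tert-butyldimethylsilyl)oxy]-6-(hydroxymethyl)dec-9-en-2-yn-4-one
Product: 7 (2Z,6R)-1-[(tert-butyldimethylsilyl)oxy]-6-(hydroxymethyl)-2-iododeca-2,9-dien-4-one
Conditions: NaI (1.5 equiv), AcOH (2 equiv), MeCN, 0 → 25 °C, dark
Reagents that add atoms: sodium iodide, [Na+].[I-]
Why: Conjugate hydroiodination of an ynone, in which iodide adds to the β-carbon and anti protonation of the allenolate gives the kinetic (Z)-β-iodo enone with iodine cis to the carbonyl carbon, the geometry the later lactonisation needs.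

Step 4
Reactants: 7 (2Z,6R)-1-[(tert-butyldimethylsilyl)oxy]-6-(hydroxymethyl)-2-iododeca-2,9-dien-4-one
Product: 8 (2Z,4R,6R)-1-[(tert-butyldimethylsilyl)oxy]-6-(hydroxymethyl)-2-iododeca-2,9-dien-4-ol
Conditions: (S)-2-methyl-CBS-oxazaborolidine (0.2 equiv), catecholborane (2.5 equiv), toluene, −78 °C; then aq NaHCO3
Reagents that add atoms: none
Why: Corey–Bakshi–Shibata reduction, in which the iodoalkenyl group acts as the large substituent so the (S)-oxazaborolidine delivers hydride 1,2 to give the (4R)-allylic alcohol (future C11a) under reagent control, and catecholborane at −78 °C leaves the terminal alkene and vinyl iodide alone.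

Step 5
Reactants: 8 (2Z,4R,6R)-1-[(tert-butyldimethylsilyl)oxy]-6-(hydroxymethyl)-2-iododeca-2,9-dien-4-ol
Product: 9 (5R)-3-{[(tert-butyldimethylsilyl)oxy]methyl}-5-[(2R)-2-(hydroxymethyl)hex-5-en-1-yl]furan-2(5H)-one
Conditions: PdCl2(PPh3)2 (5 mol %), CO (1 atm), K2CO3 (2 equiv), THF, 25–40 °C
Reagents that add atoms: carbon monoxide, [C-]#[O+]
Why: Palladium-catalysed carbonylative lactonisation of a (Z)-γ-iodo allylic alcohol, in which zerovalent palladium inserts into the C–I bond, CO inserts, and the cis secondary hydroxyl captures the acylpalladium in a five-membered closure that outruns the remote primary alcohol, with both stereocentres unchanged.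

Step 6
Reactants: 10 glyoxylic acid monohydrate; 11 methyl 2-(bromomethyl)prop-2-enoate
Product: 12 (2RS)-2-hydroxy-4-(methoxycarbonyl)pent-4-enoic acid
Conditions: In powder (1.1 equiv), THF/H2O (1:1), 25 °C; then 1 M HCl, extraction, used crude
Reagents that add atoms: none
Why: Indium-mediated Barbier allylation in water, which adds the allylindium species from 11 to the aldehyde of unprotected glyoxylic acid; the new carbinol centre is racemic, which does not matter because it becomes a planar radical in step 9.

Step 7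
Reactants: 12 (2RS)-2-hydroxy-4-(methoxycarbonyl)pent-4-enoic acid; 13 (2R)-2-methylbutanoic acid
Product: 15 (2RS)-4-(methoxycarbonyl)-2-{[(2R)-2-methylbutanoyl]oxy}pent-4-enoic acid, via (2R)-2-methylbutanoyl chloride 14 (not isolated)
Conditions: 13 (2.2 equiv), (COCl)2, DMF (cat.), CH2Cl2, 0 → 25 °C; then 12, pyridine, CH2Cl2, 0 °C; H2O work-up
Reagents that add atoms: none
Why: O-Acylation of an α-hydroxy acid by an acid chloride with pyridine only (no stronger amine, so the α-stereocentre of the acyl chloride is not racemised via the ketene), giving a 1:1 pair of C2 epimers that both converge in step 9.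

Step 8
Reactants: 9 (5R)-3-{[(tert-butyldimethylsilyl)oxy]methyl}-5-[(2R)-2-(hydroxymethyl)hex-5-en-1-yl]furan-2(5H)-one; 15 (2RS)-4-(methoxycarbonyl)-2-{[(2R)-2-methylbutanoyl]oxy}pent-4-enoic acid
Product: 16 (2RS,4E,8R)-8-(hydroxymethyl)-4-(methoxycarbonyl)-2-{[(2R)-2-methylbutanoyl]oxy}-9-[(2R)-4-{[(tert-butyldimethylsilyl)oxy]methyl}-5-oxo-2,5-dihydrofuran-2-yl]non-4-enoic acid
Conditions: second-generation Hoveyda–Grubbs catalyst (5 mol %), 15 (2 equiv), CH2Cl2, 40 °C
Reagents that add atoms: none
Why: Olefin cross-metathesis between a terminal alkene and a gem-disubstituted itaconate-type acrylate that does not homodimerise, which gives the trisubstituted enoate under thermodynamic control with the alkyl chain trans to CO2Me (E, the geometry required in the ring) and tolerates the free OH and CO2H groups.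

Step 9
Reactants: 16 (2RS,4E,8R)-8-(hydroxymethyl)-4-(methoxycarbonyl)-2-{[(2R)-2-methylbutanoyl]oxy}-9-[(2R)-4-{[(tert-butyldimethylsilyl)oxy]methyl}-5-oxo-2,5-dihydrofuran-2-yl]non-4-enoic acid
Product: 17 methyl (3aS,4R,6E,10R,11aR)-10-(hydroxymethyl)-3-methylidene-4-{[(2R)-2-methylbutanoyl]oxy}-2-oxo-2,3,3a,4,5,8,9,10,11,11a-decahydrocyclodeca[b]furan-6-carboxylate (CNP0141952.3)
Conditions: [Ir{dF(CF3)ppy}2(dtbbpy)]PF6 (2 mol %), K2HPO4 (1.2 equiv), DMF (1 mM), 450 nm LEDs, 25 °C, degassed
Reagents that add atoms: none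
Why: Proposed new method: photoredox decarboxylative radical macrocyclisation with addition–elimination, in which excited trivalent iridium oxidises the carboxylate, loss of CO2 gives the nucleophilic α-acyloxy radical at the future C4, this adds 10-exo to the β-carbon of the electron-poor butenolide on the face anti to the C11a side chain (setting C3a with the trans ring fusion), divalent iridium reduces the resulting α-lactone radical to the enolate, which expels silanolate (E1cB) to reveal the methylidene lactone, and C4 (R) is set by the ring-closing transition state that keeps the acyloxy group on the periphery; the closest known chemistry is the photoredox decarboxylative Giese addition of α-oxy acids, radical allylation of Morita–Baylis–Hillman-type acceptors by addition–β-elimination, and alkyl-radical macrocyclisation onto acrylates.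

**Compound list**
1 | furan-2(5H)-one | O=C1OCC=C1 | starting material
2 | but-3-en-1-ylmagnesium bromide | C=CCC[Mg]Br | starting material
3 | (4R)-4-(but-3-en-1-yl)oxolan-2-one | O=C1C[C@@H](CCC=C)CO1 | intermediate
4 | tert-butyldimethyl(prop-2-yn-1-yloxy)silane | C#CCO[Si](C)(C)C(C)(C)C | starting material
5 | lithium acetylide of 4 (not isolated) | [Li]C#CCO[Si](C)(C)C(C)(C)C | intermediate
6 | (6R)-1-[(tert-butyldimethylsilyl)oxy]-6-(hydroxymethyl)dec-9-en-2-yn-4-one | C=CCC[C@@H](CO)CC(=O)C#CCO[Si](C)(C)C(C)(C)C | intermediate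
7 | (2Z,6R)-1-[(tert-butyldimethylsilyl)oxy]-6-(hydroxymethyl)-2-iododeca-2,9-dien-4-one | C=CCC[C@@H](CO)CC(=O)/C=C(\I)CO[Si](C)(C)C(C)(C)C | intermediate
8 | (2Z,4R,6R)-1-[(tert-butyldimethylsilyl)oxy]-6-(hydroxymethyl)-2-iododeca-2,9-dien-4-ol | C=CCC[C@@H](CO)C[C@@H](O)/C=C(\I)CO[Si](C)(C)C(C)(C)C | intermediate
9 | (5R)-3-{[(tert-butyldimethylsilyl)oxy]methyl}-5-[(2R)-2-(hydroxymethyl)hex-5-en-1-yl]furan-2(5H)-one | C=CCC[C@@H](CO)C[C@H]1OC(=O)C(CO[Si](C)(C)C(C)(C)C)=C1 | intermediate
10 | glyoxylic acid monohydrate (2,2-dihydroxyacetic acid) | OC(O)C(=O)O | starting material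
11 | methyl 2-(bromomethyl)prop-2-enoate | C=C(CBr)C(=O)OC | starting material
12 | (2RS)-2-hydroxy-4-(methoxycarbonyl)pent-4-enoic acid | C=C(C(=O)OC)CC(O)C(=O)O | intermediate
13 | (2R)-2-methylbutanoic acid | OC(=O)[C@H](C)CC | starting material
14 | (2R)-2-methylbutanoyl chloride (not isolated) | ClC(=O)[C@H](C)CC | intermediate
15 | (2RS)-4-(methoxycarbonyl)-2-{[(2R)-2-methylbutanoyl]oxy}pent-4-enoic acid | C=C(C(=O)OC)CC(OC(=O)[C@H](C)CC)C(=O)O | intermediate
16 | (2RS,4E,8R)-8-(hydroxymethyl)-4-(methoxycarbonyl)-2-{[(2R)-2-methylbutanoyl]oxy}-9-[(2R)-4-{[(tert-butyldimethylsilyl)oxy]methyl}-5-oxo-2,5-dihydrofuran-2-yl]non-4-enoic acid | OC[C@H](CC/C=C(/C(=O)OC)CC(OC(=O)[C@H](C)CC)C(=O)O)C[C@H]1OC(=O)C(CO[Si](C)(C)C(C)(C)C)=C1 | intermediate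
17 | methyl (3aS,4R,6E,10R,11aR)-10-(hydroxymethyl)-3-methylidene-4-{[(2R)-2-methylbutanoyl]oxy}-2-oxo-2,3,3a,4,5,8,9,10,11,11a-decahydrocyclodeca[b]furan-6-carboxylate | C=C1C(=O)O[C@@H]2C[C@H](CO)CC/C=C(/C(=O)OC)C[C@@H](OC(=O)[C@H](C)CC)[C@@H]12 | target

**Totals:** 9 steps; longest linear sequence 7 (steps 1, 2, 3, 4, 5, 8, 9).

**Three steps most likely to fail, with fallbacks**

Step 9 (radical macrocyclisation). The likely failure modes are:
- slow ten-membered ring closure;
- 1,5-hydrogen transfer from the allylic C8 methylene to the C4 radical;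
- protonation of the enolate before silanolate leaves;
- the wrong C4 epimer.

Fallback, setting out from 9 (with 15) and returning at 17: change the order of bond formation. Under the same photocatalyst and base, 15 is added slowly to an excess of 9, so the α-acyloxy radical adds intermolecularly anti to the side chain and silanolate is lost. After separation from its C4 epimer this gives the open-chain diene methyl (4R)-4-{(2R,3S)-2-[(2R)-2-(hydroxymethyl)hex-5-en-1-yl]-4-methylidene-5-oxooxolan-3-yl}-2-methylidene-4-{[(2R)-2-methylbutanoyl]oxy}butanoate F1. Ring-closing metathesis of F1 (second-generation Hoveyda–Grubbs catalyst, toluene, 1 mM, 80 °C) then forms the C6=C7 bond and gives 17.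

Step 4 (CBS reduction, together with the sensitive iodo enone 7). The (Z)-β-iodo enone may isomerise or lose iodide, and the CBS facial selectivity with a cis-iodoalkenyl group is untested. Fallback, setting out from 6 and returning at 8: reduce the ynone first by Noyori transfer hydrogenation (RuCl[(R,R)-TsDPEN](p-cymene), i-PrOH, 25 °C) to (4R,6R)-1-[(tert-butyldimethylsilyl)oxy]-6-(hydroxymethyl)dec-9-en-2-yn-4-ol F2. Hydroxyl-directed trans-hydrosilylation (Et3SiH, [Cp*Ru(MeCN)3]PF6, CH2Cl2, 0 °C) places silicon on the alkyne carbon distal to the free hydroxyl and gives (2Z,4R,6R)-1-[(tert-butyldimethylsilyl)oxy]-6-(hydroxymethyl)-2-(triethylsilyl)deca-2,9-dien-4-ol F3. Iododesilylation with retention (N-iodosuccinimide, hexafluoroisopropanol, 0 °C) gives 8.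

Step 1 (asymmetric conjugate addition to the butenolide). Furan-2(5H)-one is a poorer substrate than acyclic enoates for this reaction (polymerisation, modest ee). Fallback, setting out from 2 and returning at 3: add 2 to the acyclic acceptor methyl (E)-4-[(tert-butyldimethylsilyl)oxy]but-2-enoate (CuI/Tol-BINAP, t-BuOMe, −40 °C; then 1 M HCl quench) to give methyl (3R)-3-{[(tert-butyldimethylsilyl)oxy]methyl}hept-6-enoate F4. Treatment with 1 M HCl in THF at 25 °C removes the silyl group and the hydroxy ester lactonises to 3.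

**Further compounds**
F1 | step 9 | methyl (4R)-4-{(2R,3S)-2-[(2R)-2-(hydroxymethyl)hex-5-en-1-yl]-4-methylidene-5-oxooxolan-3-yl}-2-methylidene-4-{[(2R)-2-methylbutanoyl]oxy}butanoate | C=C1C(=O)O[C@H](C[C@H](CO)CCC=C)[C@H]1[C@H](OC(=O)[C@H](C)CC)CC(=C)C(=O)OC
F2 | step 4 | (4R,6R)-1-[(tert-butyldimethylsilyl)oxy]-6-(hydroxymethyl)dec-9-en-2-yn-4-ol | C=CCC[C@@H](CO)C[C@@H](O)C#CCO[Si](C)(C)C(C)(C)C
F3 | step 4 | (2Z,4R,6R)-1-[(tert-butyldimethylsilyl)oxy]-6-(hydroxymethyl)-2-(triethylsilyl)deca-2,9-dien-4-ol | C=CCC[C@@H](CO)C[C@@H](O)/C=C(\[Si](CC)(CC)CC)CO[Si](C)(C)C(C)(C)C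
F4 | step 1 | methyl (3R)-3-{[(tert-butyldimethylsilyl)oxy]methyl}hept-6-enoate | C=CCC[C@@H](CO[Si](C)(C)C(C)(C)C)CC(=O)OC
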